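The numbers in the tables are calculated on assumed constants.

**Target plateau.** Watch the target as a share of the starting material charged. The north-east run stops near 0.268 M from 0.500 M, while the south run, alike but for 0.0130 M catalyst against 0.0250 M, reads 0.172 M at 140 min.

| flask | starting material | reagent | catalyst | time |
|---|---|---|---|---|
| north-east | 0.500 M | 1.50 M | 0.0250 M |  |
| north | 0.200 M | 1.20 M | 0.0250 M |  |
| east | 0.250 M | 1.50 M | 0.0250 M |  |
| south | 0.500 M | 1.50 M | 0.0130 M |  |
| north-west | 0.500 M | 1.50 M | 0.0250 M | 840 min |

| run | time / min | [target] / M |
|---|---|---|
| north-east run | 5.0 | 0.034 |
| north-east run | 15 | 0.077 |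
| north-east run | 29 | 0.139 |
| north-east run | 46 | 0.190 |
| north-east run | 66 | 0.228 |
| north-east run | 88 | 0.238 |
| north-east run | 110 | 0.266 |
| north-east run | 140 | 0.268 |
| north run | 5.0 | 0.022 |
| north run | 15 | 0.041 |
| north run | 29 | 0.067 |
| north run | 46 | 0.094 |
| north run | 66 | 0.109 |
| north run | 88 | 0.110 |
| north run | 110 | 0.121 |
| north run | 140 | 0.115 |
| east run | 5.0 | 0.013 |
| east run | 15 | 0.034 |
| east run | 29 | 0.066 |
| east run | 46 | 0.093 |
| east run | 66 | 0.100 |
| east run | 88 | 0.121 |
| east run | 110 | 0.126 |
| east run | 140 | 0.134 |
| south run | 5.0 | 0.016 |
| south run | 15 | 0.036 |
| south run | 29 | 0.081 |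
| south run | 46 | 0.108 |
| south run | 66 | 0.121 |
| south run | 88 | 0.156 |
| south run | 110 | 0.163 |
| south run | 140 | 0.172 |

(each reading ± 0.005 M)

- Overall: starting material + reagent -> target, with catalyst as catalyst.
- Constant volume, constant temperature.
- What is held in complexes is read along with the free species.
- "The second partner" is reagent.
- An order is taken over about fifteen percent of the charge, up and down.

1. the exponent of [catalyst] in the starting rate at the charge of the north-east run (at the point where two percent of the starting material have become target)
2. the exponent of [reagent] in the starting rate at the charge of the north-east run (at the point where two percent of the starting material have become target)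
3. target in the north-west run at 840 min, as a share of the starting material charged

**Kept share.** Reckon with the fraction left, not the fraction made. The east run, with 0.250 M charged, reads 53.6% at 140 min, the same share as the north-east run's 53.6%. So take my own reading: starting material leaves by two first-order branches, a catalysed one into target with pseudo-first-order constant k_c, and a drain with constant k_d that ignores the catalyst. The fraction left is then exp(−λt), with λ = k_c + k_d, and the plateau is the kept share f, the selectivity k_c/λ.

**North-east numbers.** At 29 min the north-east run has 48.1% of its plateau still to make, so λ reads 0.0252 min⁻¹. Then k_c reads 0.0135 min⁻¹ and k_d reads 0.0117 min⁻¹.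

**South comparison.** Scale k_c with the catalyst, and the south run has 0.00703 min⁻¹. In this reckoning its kept share is 37.5%, lower than the north-east share because its k_c is smaller against the same k_d; the south k_c stands below k_d, whereas the north-east k_c stands above it. With 0.0187 min⁻¹ as its λ, the south run should hold 0.174 M at 140 min, and the reading is 0.172 M.

**The forecast.** It gives 1 for catalyst, −1 for reagent and 56% for the north-west run, holding that “the catalyst is probably dying rather than the reaction reaching equilibrium”. My reckoning differs: it puts the drain on the starting material. It gives 53.6% for the north-west run, whose charge is the north-east one and where hardly any starting material remains at 840 min.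

**Flask result.** The simulation gives 1.0 for catalyst, −0.98 for reagent and 54.5% for the north-west run, 0.90 percentage points above the kept share of 53.6% read from the north-east run.

    catalyst + starting material → catalyst-substrate complex (9.960 M⁻¹ min⁻¹)
    catalyst-substrate complex + reagent → target + catalyst (56.16 M⁻¹ min⁻¹)
    catalyst + reagent ⇌ idle catalyst-reagent complex, settled at all times (12.30 M⁻¹)
    starting material → decomposed substrate (0.01188 min⁻¹)

In the north-west run, catalysed uptake and decomposition ran side by side while starting material was there; at the start 94.6% of the catalyst was held as idle catalyst-reagent complex, the resting state, and the catalysed constant stood at 0.0128 min⁻¹ beside 0.0119 min⁻¹ for decomposition. By 840 min in the north-west run the reagent, bound forms counted, stood at 1.23 M, and the starting material had become target, 54.5%, and decomposed substrate, 45.5%.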